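(The readings come from a simulation with constants of no real substance; the scatter is artificial.)

Late times were my first concern: what still took the target away there? The winter run had this same charge, but it stopped at 2.50 min.

- winter: starting material 0.039 M; first nucleophile 0.078 M; second nucleophile 0.0429 M; protic impurity 0.039 M; the very flask that is asked about, followed so far
- flask: starting material 0.039 M; first nucleophile 0.0780 M; second nucleophile 0.0429 M; protic impurity 0.0390 M; time 15 min

winter run (percent of the starting material charged)

| time / min | target / % | other capture product / % |
|---|---|---|
| 0.667 | 46.4 | 22.7 |
| 1.33 | 40.5 | 20.8 |
| 2.00 | 36.0 | 21.6 |
| 2.50 | 33.6 | 22.5 |

(scatter of a reading: 0.5 percentage points)

- what is said of target includes crystals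
- crystals is a solid; its amount is given per volume of the solution
- what was read earlier has a scatter of 0.5 percentage points, one standard deviation
- steps under discussion: starting material -> intermediate; first nucleophile + intermediate -> target; second nucleophile + intermediate -> other capture product; intermediate -> solvolysis product; starting material + protic impurity -> quenched substrate; second nucleophile + target -> over-reaction product; crystals <-> target

1. share of target in target plus other capture product at 0.60 s
2. share of target in target plus other capture product at 15 min

In that run the other capture product read 22.7 % and then 22.5 %, while the target fell from 46.4 % to 33.6 %. The listed step that destroys target is its reaction with second nucleophile. Each starting material gave at most one target or one other capture product, and each of those cost at most one second nucleophile. The charges gave 1.10 for the quantity I carried, the cover: second nucleophile charged per starting material charged. This cover was more than one, so starting material was the limiting reagent, and second nucleophile couldn't fall under 3.90 mM in this flask.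

As an estimate, a straight line through the first and last winter target readings reached zero 4.81 min after the last reading, and the flask ran 12.5 min past that reading. I committed to a late share under 5%, and made no early reckoning.

I went through the settings by hand. More second nucleophile raised the cover, so the late share should stay near zero. More starting material lowered the cover, and below one the second nucleophile could give out with target still standing.

The forecast gave 72 % at 0.60 s and 28 % at 15 min, against my late limit of 5%, and noted: “That hints at crystals shielding some target, since only dissolved target reacts.”

The flask gave 75.7 % at 0.60 s and 0.708 % at 15 min.

starting material → intermediate (k = 0.130 /s); first nucleophile + intermediate → target (k = 52.0 /M/s); second nucleophile + intermediate → other capture product (k = 30.0 /M/s); intermediate → solvolysis product (k = 0.350 /s); starting material + protic impurity → quenched substrate (k = 0.180 /M/s); second nucleophile + target → over-reaction product (k = 0.950 /M/s); crystals ⇌ target, rate k7*(cs7 - [target]) while solid is left; crystals form when [target] > cs7 (solubility = 2.50 mM, k = 0.100 /s) By the over-reaction path alone, dissolved target had a half-life of 0.28 min at the charged second nucleophile, shorter than the 15 min run. In this flask, of cover 1.10, target ended at 0.154 %, with 20.1 % of the second nucleophile charge left. The neighbour with 0.073 M of second nucleophile, cover 1.87, ended at a share of 0 %. The neighbour with 0.16 M of starting material had a cover of 0.268. Its second nucleophile ended at 0.204 % of charge, its target at 43.7 %, and its share at 66.7 %.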